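Readings and results are simulated for an exercise; scatter was added.

Elm carried 2.33 times the charge of birch, yet, hand against hand, the two runs fall together.

common to all: gas 110 mM (held)
- birch: left-handed substrate 0.60 M; right-handed substrate 0.60 M; run made earlier
- elm: left-handed substrate 1.4 M; right-handed substrate 1.4 M; run made earlier
- teal: left-handed substrate 0.90 M; right-handed substrate 0.90 M; time 10 h
- green: left-handed substrate 0.90 M; right-handed substrate 0.90 M; time 2.5 h

| run | time / h | right-handed substrate / % | left-handed substrate / % |
|---|---|---|---|
| birch | 1.00 | 50.7 | 48.6 |
| birch | 3.00 | 50.3 | 43.6 |
| birch | 6.00 | 48.2 | 39.4 |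
| birch | 8.00 | 47.4 | 37.6 |
| birch | 12.0 | 44.5 | 34.0 |
| elm | 1.00 | 50.9 | 48.8 |
| elm | 3.00 | 48.8 | 44.4 |
| elm | 6.00 | 47.9 | 40.3 |
| elm | 8.00 | 45.7 | 37.4 |
| elm | 12.0 | 44.5 | 33.2 |

(scatter of a reading: 0.5 percentage points)

- reagent is single-handed; left-handed substrate and right-handed substrate are mirror images of each other, charged as a racemate, each of them at the stated concentration
- the earlier runs were read with a standard deviation of 0.5 percentage points
- at the start none of the gas is in solution
- an excess is below zero if the other one leads
- the handed part of reagent does not stay in what it makes, so the products of the two hands are mirror images too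

* which one finishes higher in excess of right-handed substrate over left-handed substrate among what is left of the two ("neither" within 2 percentage points) (teal / green / neither)
* excess of right-handed substrate over left-handed substrate among what is left of the two at the end, teal
* excess of right-handed substrate over left-handed substrate among what is left of the two at the end, green

I work with the fraction left of each hand and divide one by the other at the same clock time. The two hands start equal, so the excess is one minus this ratio over one plus it. Between the readings at 8.00 h and 12.0 h, the four readings give 0.780 at teal's 10 h for the hand ratio, the fraction of left-handed substrate left over the fraction of right-handed substrate left. So I expect 12.3% for teal. Green, stopped at 2.5 h, interpolates to 0.906, hence 4.94%. Teal therefore stands higher than green by 7.4 percentage points.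

Is one number enough? The ratio at 8.00 h is 0.793 in birch and 0.818 in elm, and at 12.0 h it is 0.764 and 0.746. Elm lies above birch, then below, so I read no trend with charge in these two runs and treat the loss of each hand as pseudo-first-order.

The forecast says teal, with 12.4% for teal and 5.1% for green, because “only the stop time matters”. It rests on the same readings, so its closeness to mine is no check.

The flask gives teal, with 12.3% for teal and 4.38% for green.

    reagent + left-handed substrate → left-handed product (k = 1.10 × 10⁻⁴ /M/s)
    reagent + right-handed substrate → right-handed product (k = 5.30 × 10⁻⁶ /M/s)
    left-handed substrate ⇌ right-handed substrate (k = 1.50 × 10⁻⁵ /s)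
    2 reagent → homo dimer (k = 7.20 × 10⁻⁵ /M/s)
    reagent ⇌ dormant form (K = 3.40, k = 1.30 × 10⁻⁵ /s)
    gas ⇌ reagent, rate k6*(csat - [reagent]) (kL = 0.00640 /s)

Teal keeps 71% of its left-handed substrate and 91% of its right-handed substrate, a ratio of 0.780. Its neighbour, the same flask as teal read at 40 h, keeps 37% of its left-handed substrate and 54% of its right-handed substrate. That makes a hand ratio of 0.693, and one minus it over one plus it gives about 18.2%. This neighbour has run 4.00 times as long as teal, while the logarithm of its ratio is 1.48 times that of my 0.780 for teal.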